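**Retrosynthetic overview**
1. Feature used: ring A (the 6,6-dimethylcyclohexa-2,4-dienone with the quaternary C6 that bears two CH3) and ring B (the benzene ring of the chromene) are the same butanoylphloroglucinol, joined through C4(ring A)–CH2–C6(chromene). Ring A is a dearomatized copy of ring B.
2. Key disconnection: the two C6–CH3 bonds of ring A are cut last. The precursor is an all-aromatic diarylmethane whose trihydroxyphenyl ring has a single C–H, and a site-selective dearomative gem-dimethylation turns this flat ring into ring A.
3. That precursor comes from the C2-symmetric methylenebis(butanoylphloroglucinol) by desymmetrization: one pyran ring (C4–C4a and O1–C2 bonds) is annulated with 3-methylbut-2-enal by condensation and oxa-6π electrocyclization.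
4. The symmetric dimer is a homocoupling of butanoylphloroglucinol with formaldehyde, so no cross-coupling selectivity has to be solved. The monomer comes from phloroglucinol and butanoyl chloride.
5. Order of ring events: both carbocycles start as benzene rings, then the CH2 bridge, then the pyran ring, then ring A is dearomatized last.

Key step: step 4

Remark: the target has no stereocentre and no stereogenic double bond (C3=C4 of the chromene is cis by ring constraint), so it is achiral and needs no enantiocontrol; the SMILES shows one tautomer of the enolized β-triketone, and the tautomers interconvert.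

**Route**

Step 1
Reactants: 1 phloroglucinol (benzene-1,3,5-triol); 2 butanoyl chloride
Product: 3 1-(2,4,6-trihydroxyphenyl)butan-1-one
Conditions: AlCl3 (3.5 equiv), MeNO2/CH2Cl2, 0 °C → 40 °C; then ice/1 M HCl
Reagents that add atoms: none
Why: Friedel–Crafts acylation of the C3-symmetric, highly activated arene should stop after one C-acylation because the aryl ketone is deactivated as its aluminium chelate; no stereocentre is formed.

Step 2
Reactants: 3 1-(2,4,6-trihydroxyphenyl)butan-1-one (two molecules per bridge, used in excess)
Product: 5 bis(3-butanoyl-2,4,6-trihydroxyphenyl)methane, via hydroxymethyl ketone 4 (not isolated)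
Conditions: 3 (3.0 equiv), 37% aq. CH2O (1.0 equiv), 1% aq. KOH, 0 °C → rt; then 1 M HCl; unreacted 3 recovered
Reagents that add atoms: formaldehyde (C=O)
Why: Base-mediated phenol–formaldehyde condensation (Lederer–Manasse hydroxymethylation to 4, then displacement of the benzylic hydroxyl by a second phenolate in an elimination–addition) should give the symmetric diarylmethane, the excess of 3 keeping each reactive benzylic intermediate supplied with monomer rather than with dimer so that trimers stay minor.

Step 3
Reactants: 5 bis(3-butanoyl-2,4,6-trihydroxyphenyl)methane; 6 3-methylbut-2-enal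
Product: 8 1-[6-(3-butanoyl-2,4,6-trihydroxybenzyl)-5,7-dihydroxy-2,2-dimethyl-2H-chromen-8-yl]butan-1-one, via oxatriene 7 (not isolated)
Conditions: 5 (2.5 equiv), 6 (1.0 equiv), EDDA (20 mol %), 1,4-dioxane, 80 °C; unreacted 5 recovered
Reagents that add atoms: none
Why: Amine-catalysed Knoevenagel-type condensation at a free ring C–H gives the (Z)-1-oxatriene 7, which should close by oxa-6π electrocyclization to the 2H-chromene (formal [3+3] annulation); each ring of 5 has one C–H and can be annulated only once, the excess of 5 favours mono-annulation of the two equivalent rings, and closure on the oxygen next to the acyl-bearing carbon, through the dienone tautomer that has the acylfilicinic acid arrangement, should give the 8-acyl chromene, the mode of closure generally seen with 3-alkylated acylphloroglucinols.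

Step 4
Reactants: 8 1-[6-(3-butanoyl-2,4,6-trihydroxybenzyl)-5,7-dihydroxy-2,2-dimethyl-2H-chromen-8-yl]butan-1-one
Product: 10 target, via monomethyl arene 9 (not isolated)
Conditions: NaOMe (3.0 equiv), MeI (2.1 equiv), MeOH, Ar, 0 °C → rt; then 1 M HCl
Reagents that add atoms: iodomethane (CI)
Why: The polyphenolate of 8 should be C-methylated by SN2 attack on MeI at C5 of the trihydroxybenzyl ring, the only ring carbon of the molecule that still bears hydrogen and lies between two phenolate oxygens, to give 9, and renewed deprotonation and a second C-methylation at the same carbon then break the aromaticity and leave the enolized β-triketone of ring A. The closest known reaction type is the alkoxide/MeI double C-methylation of acylphloroglucinols, 3-alkylated ones included, to acylfilicinic acids. No ring is closed: the benzene ring itself becomes the cyclohexa-2,4-dienone, and the new C(CH3)2 carbon carries two identical groups, so no stereocentre arises. The step needs C- over O-alkylation, attack at the methyl-bearing carbon of 9 in preference to the two bridge-bearing carbons (C1 of the benzyl ring and C6 of the chromene), a stop after two methyl groups and an intact CH2 bridge. Methanol as a hydrogen-bond donor favours C-alkylation, the methyl-bearing carbon is the least hindered of the substituted positions, and ring A once formed is a vinylogous acid whose delocalized anion is a far weaker nucleophile than a phloroglucinolate, so that 2.1 equiv of MeI should be consumed before over-methylation sets in. Keeping the mixture at or below room temperature should suppress the base-induced retro-Michael cleavage of the bridge, which is a reaction of hot alkali.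

**Compound list**
1 | phloroglucinol (benzene-1,3,5-triol) | Oc1cc(O)cc(O)c1 | starting material
2 | butanoyl chloride | CCCC(=O)Cl | starting material
3 | 1-(2,4,6-trihydroxyphenyl)butan-1-one | CCCC(=O)c1c(O)cc(O)cc1O | intermediate
4 | 1-[2,4,6-trihydroxy-3-(hydroxymethyl)phenyl]butan-1-one (formed in the flask, not isolated) | CCCC(=O)c1c(O)cc(O)c(CO)c1O | intermediate
5 | bis(3-butanoyl-2,4,6-trihydroxyphenyl)methane | CCCC(=O)c1c(O)cc(O)c(Cc2c(O)cc(O)c(C(=O)CCC)c2O)c1O | intermediate
6 | 3-methylbut-2-enal | CC(C)=CC=O | starting material
7 | (6Z)-2-butanoyl-4-(3-butanoyl-2,4,6-trihydroxybenzyl)-3,5-dihydroxy-6-(3-methylbut-2-en-1-ylidene)cyclohexa-2,4-dien-1-one (formed in the flask, not isolated) | O=C1C(C(=O)CCC)=C(O)C(Cc2c(O)cc(O)c(C(=O)CCC)c2O)=C(O)/C1=C/C=C(C)C | intermediate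
8 | 1-[6-(3-butanoyl-2,4,6-trihydroxybenzyl)-5,7-dihydroxy-2,2-dimethyl-2H-chromen-8-yl]butan-1-one | CCCC(=O)c1c(O)cc(O)c(Cc2c(O)c3c(c(C(=O)CCC)c2O)OC(C)(C)C=C3)c1O | intermediate
9 | 1-[6-(3-butanoyl-2,4,6-trihydroxy-5-methylbenzyl)-5,7-dihydroxy-2,2-dimethyl-2H-chromen-8-yl]butan-1-one (formed in the flask, not isolated) | CCCC(=O)c1c(O)c(C)c(O)c(Cc2c(O)c3c(c(C(=O)CCC)c2O)OC(C)(C)C=C3)c1O | intermediate
10 | 2-butanoyl-4-[(8-butanoyl-5,7-dihydroxy-2,2-dimethyl-2H-chromen-6-yl)methyl]-3,5-dihydroxy-6,6-dimethylcyclohexa-2,4-dien-1-one | CCCC(=O)C1=C(O)C(Cc2c(O)c3c(c(C(=O)CCC)c2O)OC(C)(C)C=C3)=C(O)C(C)(C)C1=O | target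

**Step count**
Total steps: 4. Longest linear sequence: 4 (1 → 3 → 5 → 8 → 10).

**Steps most likely to fail**

Step 4 (key step). The methylation may go to the bridge-bearing ring carbons of either ring or to oxygen, may run on to a third methyl group, or the base may cleave and scramble the methylene bridge by retro-Michael reaction. The fallback sets out from 3 and comes back to the route at 10, and it moves the dearomatization to the monomer, where no second ring competes. Compound 3 is treated with NaOMe/MeI in MeOH to give 2-butanoyl-3,5-dihydroxy-6,6-dimethylcyclohexa-2,4-dien-1-one F1. F1 is condensed with formaldehyde in 1% aq. KOH at 0 °C in the presence of an excess of 3 to give the mixed dimer 2-butanoyl-4-(3-butanoyl-2,4,6-trihydroxybenzyl)-3,5-dihydroxy-6,6-dimethylcyclohexa-2,4-dien-1-one F2. The dienone ring of F2 has no ring C–H, so annulation with 6 (EDDA, 1,4-dioxane, 80 °C) can take place only at the single aromatic C–H and should give 10.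

Step 3. The annulation may take place on both rings, the pyran may close on the oxygen para to the acyl group, or conversion may stay low because the desymmetrization is statistical. The fallback sets out from 3 and comes back to the route at 8, and it builds the pyran ring on the monomer and joins the halves by a directed cross-coupling. An excess of 3 is condensed with 6 (EDDA, 1,4-dioxane, 80 °C) to give 1-(5,7-dihydroxy-2,2-dimethyl-2H-chromen-8-yl)butan-1-one F3, and any regioisomer is removed at this stage. A Mannich reaction of F3 with formaldehyde and dimethylamine in EtOH should give 1-{6-[(dimethylamino)methyl]-5,7-dihydroxy-2,2-dimethyl-2H-chromen-8-yl}butan-1-one F4 at its only free ring position. Heating F4 with an excess of 3 in 1,4-dioxane (elimination–addition with loss of dimethylamine) should give 8.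

Step 2. The condensation may run on to trimers and higher oligomers, because the dimer still has one free C–H on each ring. The fallback sets out from 3 and comes back to the route at 5, and it replaces the direct condensation by a stepwise union through an isolated electrophile precursor. Compound 3 is aminomethylated once with formaldehyde and dimethylamine (1 equiv each, EtOH, rt) to give 1-{3-[(dimethylamino)methyl]-2,4,6-trihydroxyphenyl}butan-1-one F5. F5 is purified and then heated with an excess of 3 in 1,4-dioxane, where elimination–addition with loss of dimethylamine should give 5.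

**Further compounds**
F1 | step 4 | 2-butanoyl-3,5-dihydroxy-6,6-dimethylcyclohexa-2,4-dien-1-one | CCCC(=O)C1=C(O)C=C(O)C(C)(C)C1=O
F2 | step 4 | 2-butanoyl-4-(3-butanoyl-2,4,6-trihydroxybenzyl)-3,5-dihydroxy-6,6-dimethylcyclohexa-2,4-dien-1-one | CCCC(=O)C1=C(O)C(Cc2c(O)cc(O)c(C(=O)CCC)c2O)=C(O)C(C)(C)C1=O
F3 | step 3 | 1-(5,7-dihydroxy-2,2-dimethyl-2H-chromen-8-yl)butan-1-one | CCCC(=O)c1c(O)cc(O)c2C=CC(C)(C)Oc12
F4 | step 3 | 1-{6-[(dimethylamino)methyl]-5,7-dihydroxy-2,2-dimethyl-2H-chromen-8-yl}butan-1-one | CCCC(=O)c1c(O)c(CN(C)C)c(O)c2C=CC(C)(C)Oc12
F5 | step 2 | 1-{3-[(dimethylamino)methyl]-2,4,6-trihydroxyphenyl}butan-1-one | CCCC(=O)c1c(O)cc(O)c(CN(C)C)c1O
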